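The numbers in the tables are simulated with constants of no real substance; the scatter is artificial.

Early times pointed to something at work on Q. At 0.417 min, with one portion in, cedar held 0.5% of J and elm 4.3%, a ratio read as 8.60, larger than the 4.20 that their portions and G charges give. So I set two amounts against each other: c(Z), 0.27 mM, and one portion of Q at a loading of 5 mol%, 0.300 mM. Through Q + Z -> X, Z would take nearly all of a first portion of that size.

the same everywhere: E 0.024 M; D 0.024 M; Z 0.27 mM

|  | G | Q | remark | time |
|---|---|---|---|---|
| cedar | 2 equiv | 5 mol% (in portions, 4) | run made earlier; portions every 40 s |  |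
| ash | 3.8 equiv | 5 mol% (in portions, 4) | run made earlier; portions every 40 s |  |
| elm | 3 equiv | 14 mol% (in portions, 4) | run made earlier; portions every 40 s |  |
| red | 3.00 equiv | 5 mol% (in portions, 4) | the portions of Q follow each other after 10 s, the first at the start | 6.0 min |
| violet | 3.00 equiv | 5 mol% (in portions, 4) | the portions of Q follow each other after 150 s, the first at the start | 6.0 min |
| amber | 6.00 equiv | 20 mol% (in portions, 4) | the portions of Q follow each other after 40 s, the first at the start | 6.0 min |
| grey | 3.00 equiv | 5 mol% (in portions, 4) | the portions of Q follow each other after 40 s, the first at the start | 6.0 min |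

| run | time / min | J / % | E / % |
|---|---|---|---|
| cedar | 0.417 | 0.5 | 49.2 |
| cedar | 1.00 | 2.3 | 48.0 |
| cedar | 2.00 | 7.5 | 42.6 |
| cedar | 3.00 | 15.0 | 35.3 |
| cedar | 4.00 | 21.0 | 29.2 |
| ash | 0.417 | 0.4 | 49.0 |
| ash | 1.00 | 4.1 | 46.4 |
| ash | 2.00 | 13.3 | 36.9 |
| ash | 3.00 | 25.3 | 24.3 |
| ash | 4.00 | 32.1 | 17.4 |
| elm | 0.417 | 4.3 | 45.9 |
| elm | 1.00 | 13.0 | 37.1 |
| elm | 2.00 | 29.6 | 19.8 |
| elm | 3.00 | 41.0 | 8.4 |
| elm | 4.00 | 45.6 | 3.9 |

(standard deviation of a reading: 0.3 percentage points)

- the flasks by amount of J, in percent of the E and D together charged, highest first, at 6.0 min (red / violet / amber / grey)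
- the amount of J, in percent of the E and D together charged of the flask you put first, at 6.0 min
- the amount of J, in percent of the E and D together charged of the flask you put last, at 6.0 min

- Q is single-handed; E and D are mirror images of each other, charged as a racemate, each of them at the stated concentration
- steps thought possible: G + Q + D -> Q + L; G + Q + E -> Q + J; Q + Z -> X
- percentages count the whole charge, also what has not yet gone in

I took the E loss as pseudo-first-order: ln(c(E) before/after) = k c(G) W. In grey, Q charged so far less c(Z), summed over time, comes to 4.38 mM·min, and this working catalyst-time is W. Late cedar, with 0.930 mM working and mean c(G) 39.4 mM, reads k = 5180 M⁻² min⁻¹. W is 22.4 mM·min for amber, 5.28 mM·min for red and, with three portions in by 6.0 min, 1.53 mM·min for violet, so I ranked amber, red, grey, violet. Amber's J reckons to 50.0%. Violet's gives 21.8% at charged c(G), and 20.6% with c(G) lowered by half the G that J used.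

The forecast gave amber > red > grey > violet, 49.9% (49.3% to 50.2%) for amber and 24% (21.5% to 26.5%) for violet, citing “Z quickly killing about 0.27 mM of Q”, and my violet stands below its value.

    G + Q + D → Q + L (k = 210 M⁻² min⁻¹)
    G + Q + E → Q + J (k = 5100 M⁻² min⁻¹)
    Q + Z → X (k = 64000 M⁻¹ min⁻¹)

The flasks gave amber > red > grey > violet: amber 50.0%, red 39.8%, grey 37.0%, violet 20.5%. In amber at 0.842 min, the step to J used G at 12 times the rate of the step to L, and at 6.00 min amber held 0% of E and 21.0% of L. A neighbour of amber charged with 1.50 equiv of G has the same W, 22.4 mM·min, yet kept 11% of its E, which reads as a mean c(G) of 18.7 mM, between its charge of 36.0 mM and its final 12.7 mM.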